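No rate constant is given for this flask, so one has to be read from the spring run.

all flasks: free monomer 1.5 M; impurity 34 mM
- spring: pre-initiator 1.2 mol%; run made earlier
- flask: pre-initiator 2.5 mol%; time 25 h

- spring (time / h: monomer in chains / %, free monomer / %): 2.00: 0.3, 99.8; 4.00: 1.5, 98.9; 6.00: 2.9, 97.3; 8.00: 4.9, 94.6

(scatter of a reading: 0.3 percentage points)

- the average divides the monomer in chains by the number of chains begun, living and dead together
- the earlier runs do not show the number of chains; that part of a forecast is a guess
- no earlier run changes the charge of pre-initiator; that part of a forecast is a guess

* average number of monomer units in a chain (chains begun, living or dead) at 25 h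
* part of the free monomer that has reacted at 25 h

From 4.00 h to 8.00 h in the spring run, monomer in chains grows by a factor 3.27 and the loss of free monomer by a factor 4.91. The rate per free monomer therefore climbs with time. The loss is pseudo-first-order in free monomer, but its constant drifts upward as 2·t/(τ·τ). The last spring reading gives, as a reading with its scatter:

τ = t/sqrt(−ln f) = 34.0 h

Here τ is the acceleration time, defined by −ln f = (t/τ)·(t/τ), with f the fraction of free monomer left.

Now take the opposite outcome: free monomer still above half of its charge in the new flask at 25 h. That requires

τ > t/sqrt(ln 2) = 30.0 h

The new flask carries 2.5 mol% of pre-initiator against 1.2 mol%. Taking 1/(τ·τ) as proportional to that loading is a guess, since no earlier run varies it: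

τ = 23.5 h

This value is shorter than the limit by a factor 1.28, so the reckoning expects the new flask to pass the mark, with 67.7% reacted at 25 h. The time τ says nothing about the number of chains.

The forecast gives 55% reacted and an average chain of 45, noting “Chains begun are a guess”.

The flask gives 62.0% reacted and an average chain of 700.

    free monomer + initiator → living end + monomer in chains (k = 0.590 M⁻¹ h⁻¹)
    free monomer + living end → monomer in chains + living end, rate k2*[living end]*[free monomer] (k = 51.0 M⁻¹ h⁻¹)
    pre-initiator ⇌ initiator (K = 0.980, k = 0.0160 h⁻¹)
    initiator + impurity → spent initiator (k = 190 M⁻¹ h⁻¹)

The reckoning stands 5.7 percentage points above the computed conversion, while the chains are long in this flask partly because impurity turns initiator into spent initiator before it begins a chain. The run without that step averages 234 against 700. For the same flask left until 6.0 h, τ gives 6.28% reacted, and the computed value is 6.07%.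

The data stem from a simulated flask with made-up constants; scatter was added.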